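**Plan**

1. Numbering used (bicyclo[3.3.1]nonane): C1 benzoyl bridgehead, C2 (C–OMe), C3, C4 (C=O), C5 prenyl bridgehead, C6, C7 (side chain C1′–C4′), C8 (CMe2), C9 (bridge C=O). The retrosynthesis cuts C9–C5 and C2–C3 together, after O–CH3 (reached through S–CH3) and the C2′=C3′ alkene; then C1–C2, the lactone C–O, C4–C3, C5–prenyl, the ring O-insertion and C7–C8.
2. Enabling feature: ketone C4 has two enolisable α-carbons (C3, C5) and C1 holds two carboxyl-level carbons (C9, C2). A 1,3-dinucleophile faces a 1,3-dielectrophile, so one double Claisen closes ring B (C1–C8–C7–C6–C5–C9) and then ring A (C1–C2–C3–C4–C5–C9).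
3. Forward order: C7–C8 by conjugate addition → symmetric cyclohexanone → Baeyer–Villiger lactone → C5 prenyl and C4 ketone → seven-membered β-keto lactone (temporary ring tying the C9 carbonyl through O to C2′) → dithioester on C1 → ring B, then ring A → OMe and side chain.
4. Stereochemistry: C7 from enzymatic desymmetrisation; C1 relayed from C7 across the temporary lactone; C5 fixed by the ring closure itself; the E-alkene from a stabilised Wittig reaction.

Key step: step 9

Remark: read from the SMILES, the C7 side chain is cis to C2/C4 (endo). An untethered chair-type double Claisen would be expected to give the exo isomer, hence the lactone relay. Compounds 4 and 11 and the named reagents are taken as commercial.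

**Route**

Step 1
Reactants: 1 ethyl benzoylacetate; 2 acetone
Product: 3 ethyl 2-benzoyl-3-methylbut-2-enoate
Conditions: TiCl4, pyridine, THF, 0 °C → rt
Reagents that add atoms: none
Why: Knoevenagel condensation of a β-keto ester with a ketone under TiCl4/pyridine dehydration should give the tetrasubstituted alkylidene; no stereocentre is formed.

Step 2
Reactants: 4 8-bromo-1,4-dioxaspiro[4.5]decane; 3 ethyl 2-benzoyl-3-methylbut-2-enoate
Product: 7 ethyl 2-benzoyl-3-methyl-3-(4-oxocyclohexyl)butanoate, via Grignard reagent 5 (not isolated), via ketal adduct 6 (not isolated)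
Conditions: Mg, THF; CuBr·SMe2 (10 mol %), 3, THF, −40 → 0 °C; then 2 M HCl, THF, rt
Reagents that add atoms: water, O
Why: Copper-catalysed conjugate addition of a Grignard reagent to an alkylidene β-keto ester should form the quaternary C8 and the C7–C8 bond, and the acidic work-up hydrolyses the dioxolane; the ring is still symmetric, so only the acidic, epimerisable C1 is stereogenic.

Step 3
Reactants: 7 ethyl 2-benzoyl-3-methyl-3-(4-oxocyclohexyl)butanoate
Product: 8 ethyl 2-benzoyl-3-methyl-3-[(4R)-7-oxooxepan-4-yl]butanoate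
Conditions: Baeyer–Villiger monooxygenase (cyclohexanone monooxygenase family, variant selected for the R lactone), NADP+ (cat.), D-glucose, glucose dehydrogenase, air, phosphate buffer pH 8, 5% MeOH, 30 °C
Reagents that add atoms: dioxygen, O=O
Why: Enzymatic Baeyer–Villiger desymmetrisation of a 4-substituted cyclohexanone should distinguish the two enantiotopic α-CH2 groups and so set C7, while the remote C1 epimers are both expected to be processed in the same sense.

Step 4
Reactants: 8 ethyl 2-benzoyl-3-methyl-3-[(4R)-7-oxooxepan-4-yl]butanoate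
Product: 9 ethyl 2-benzoyl-3-methyl-3-[(4R)-6-(3-methylbut-2-en-1-yl)-7-oxooxepan-4-yl]butanoate
Conditions: LiN(i-Pr)2 (2.1 equiv), THF, −78 °C; prenyl bromide, −78 → −40 °C
Reagents that add atoms: 1-bromo-3-methylbut-2-ene (prenyl bromide), CC(C)=CCBr
Why: Lactone enolate alkylation of the dianion (the β-keto ester enolate is the unreactive site) should place the prenyl group at the only lactone α-carbon (C5); the new centre is uncontrolled and becomes planar again in step 9.

Step 5
Reactants: 9 ethyl 2-benzoyl-3-methyl-3-[(4R)-6-(3-methylbut-2-en-1-yl)-7-oxooxepan-4-yl]butanoate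
Product: 10 ethyl 2-benzoyl-3-[(3R)-1-hydroxy-5-[methoxy(methyl)carbamoyl]-8-methylnon-7-en-3-yl]-3-methylbutanoate
Conditions: MeNH(OMe)·HCl, i-PrMgCl (excess), THF, −20 → 0 °C
Reagents that add atoms: N,O-dimethylhydroxylamine hydrochloride, CNOC.Cl
Why: Aminolysis of the lactone by the chloromagnesium amide should give the Weinreb amide and free the C2′ alcohol, the β-keto ester being protected as its magnesium enolate.

Step 6
Reactants: 10 ethyl 2-benzoyl-3-[(3R)-1-hydroxy-5-[methoxy(methyl)carbamoyl]-8-methylnon-7-en-3-yl]-3-methylbutanoate; 11 5-bromo-2-methylpent-2-ene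
Product: 13 ethyl 2-benzoyl-3-[(3R)-1-hydroxy-10-methyl-5-(3-methylbut-2-en-1-yl)-6-oxoundec-9-en-3-yl]-3-methylbutanoate, via Grignard reagent 12 (not isolated)
Conditions: Mg, THF (from 11); then 10, THF, 0 °C (3.5 equiv of 12); NH4Cl
Reagents that add atoms: none
Why: Weinreb ketone synthesis: the chelated tetrahedral intermediate should stop at the ketone C4, which now carries C3 with its prenyl-bearing CH2, while the alkoxide and the β-keto ester enolate only consume base.

Step 7
Reactants: 13 ethyl 2-benzoyl-3-[(3R)-1-hydroxy-10-methyl-5-(3-methylbut-2-en-1-yl)-6-oxoundec-9-en-3-yl]-3-methylbutanoate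
Product: 14 (5R)-3-benzoyl-4,4-dimethyl-5-[7-methyl-2-(3-methylbut-2-en-1-yl)-3-oxooct-6-en-1-yl]oxepan-2-one
Conditions: DMAP (0.3 equiv), toluene (2 mM), 110 °C, 4 Å molecular sieves
Reagents that add atoms: none
Why: DMAP-catalysed transesterification of a β-keto ester through its acyl ketene, run as a lactonisation and helped by the gem-dimethyl group, should close the seven-membered β-keto lactone that ties the future C9 carbonyl to C2′.

Step 8
Reactants: 14 (5R)-3-benzoyl-4,4-dimethyl-5-[7-methyl-2-(3-methylbut-2-en-1-yl)-3-oxooct-6-en-1-yl]oxepan-2-one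
Product: 15 methyl (3R,5R)-3-benzoyl-4,4-dimethyl-5-[7-methyl-2-(3-methylbut-2-en-1-yl)-3-oxooct-6-en-1-yl]-2-oxooxepane-3-carbodithioate
Conditions: NaH (1.1 equiv), DMF–THF, 0 °C; CS2 (5 equiv); MeI (1.5 equiv), 0 °C → rt
Reagents that add atoms: carbon disulfide, S=C=S; iodomethane, CI
Why: Addition of the stabilised β-keto lactone enolate to CS2 followed by S-methylation (dithioester synthesis from a 1,3-dicarbonyl methine) is C-selective, and the small electrophile should enter pseudo-axially, anti to the C5 side chain, leaving the larger benzoyl group cis to it and so setting C1.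

Step 9
Reactants: 15 methyl (3R,5R)-3-benzoyl-4,4-dimethyl-5-[7-methyl-2-(3-methylbut-2-en-1-yl)-3-oxooct-6-en-1-yl]-2-oxooxepane-3-carbodithioate
Product: 18 (1R,5S,7R)-1-benzoyl-7-(2-hydroxyethyl)-8,8-dimethyl-3,5-bis(3-methylbut-2-en-1-yl)-2-(methylsulfanyl)bicyclo[3.3.1]non-2-ene-4,9-dione, via cyclohexanedione intermediate 16 (not isolated), via enethiol 17 (not isolated)
Conditions: t-BuOK (3.2 equiv), THF, −40 → 0 °C; then MeI (2.2 equiv), −40 °C; NH4Cl
Reagents that add atoms: iodomethane, CI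
Why: t-BuOK equilibrates the ketone enolates and only the C5 enolate has a six-membered path: it attacks the lactone carbonyl (6-exo-trig), the seven-membered lactone collapses to ring B with the new C5–C9 bond and frees the C2′ alkoxide, then the C3 enolate attacks the thiocarbonyl (6-exo-trig) with loss of methanethiolate to close ring A through the C2–C3 bond, and the resulting enethiolate is S-methylated. The closest known reaction types are the domino Dieckmann cyclisation of malonate-tethered ketones to bicyclo[3.3.1]nonane-2,4,9-triones and the thio-Claisen acylation of ketone enolates by dithioesters. C1 and C7 are already set; at C5 only the epimer with the C4 acyl group cis to the dithioester can close ring A, and the other should return through alkoxide-mediated retro-Claisen reopening. The step needs endo over exo selectivity: the C1 face syn to H7 carries benzoyl, which is not a productive acyl donor, and the dithioester is trans to the C7 arm on the lactone ring so C5 cannot reach it, which means C9 must come from the lactone and C2 from the dithioester. Loss or migration of the C1 acyl groups should be slow because the C1 carbanion would be a twisted, tert-alkyl-substituted enolate, and the enethiolate is the thermodynamic sink. Sulfur at C2 marks that carbon alone for the later methoxy group.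

Step 10
Reactants: 18 (1R,5S,7R)-1-benzoyl-7-(2-hydroxyethyl)-8,8-dimethyl-3,5-bis(3-methylbut-2-en-1-yl)-2-(methylsulfanyl)bicyclo[3.3.1]non-2-ene-4,9-dione
Product: 19 (1R,5S,7R)-1-benzoyl-7-(2-hydroxyethyl)-2-methoxy-8,8-dimethyl-3,5-bis(3-methylbut-2-en-1-yl)bicyclo[3.3.1]non-2-ene-4,9-dione
Conditions: NaOMe (1.5 equiv), MeOH, 0 °C → rt; AcOH
Reagents that add atoms: sodium methoxide, C[O-].[Na+]
Why: Addition–elimination of methoxide at the β-carbon of the β-(methylthio) enone should exchange SMe for OMe only at C2, because C4 carries no leaving group.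

Step 11
Reactants: 19 (1R,5S,7R)-1-benzoyl-7-(2-hydroxyethyl)-2-methoxy-8,8-dimethyl-3,5-bis(3-methylbut-2-en-1-yl)bicyclo[3.3.1]non-2-ene-4,9-dione
Product: 20 (1R,5S,7R)-1-benzoyl-2-methoxy-8,8-dimethyl-3,5-bis(3-methylbut-2-en-1-yl)-7-(2-oxoethyl)bicyclo[3.3.1]non-2-ene-4,9-dione
Conditions: Dess–Martin periodinane, NaHCO3, CH2Cl2, 0 °C → rt
Reagents that add atoms: none
Why: Dess–Martin oxidation of the primary alcohol should give the aldehyde under neutral conditions that leave the enol ether and the prenyl groups untouched.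

Step 12
Reactants: 20 (1R,5S,7R)-1-benzoyl-2-methoxy-8,8-dimethyl-3,5-bis(3-methylbut-2-en-1-yl)-7-(2-oxoethyl)bicyclo[3.3.1]non-2-ene-4,9-dione
Product: 21 (1R,5S,7S)-1-benzoyl-2-methoxy-8,8-dimethyl-7-[(2E)-3-methyl-4-oxobut-2-en-1-yl]-3,5-bis(3-methylbut-2-en-1-yl)bicyclo[3.3.1]non-2-ene-4,9-dione
Conditions: 2-(triphenylphosphoranylidene)propanal, toluene, 80 °C
Reagents that add atoms: 2-(triphenylphosphoranylidene)propanal, CC(C=O)=P(c1ccccc1)(c1ccccc1)c1ccccc1
Why: Wittig reaction of a stabilised ylide with the aldehyde should give the E trisubstituted enal and leave the hindered ketones alone.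

Step 13
Reactants: 21 (1R,5S,7S)-1-benzoyl-2-methoxy-8,8-dimethyl-7-[(2E)-3-methyl-4-oxobut-2-en-1-yl]-3,5-bis(3-methylbut-2-en-1-yl)bicyclo[3.3.1]non-2-ene-4,9-dione
Product: 22 (1R,5S,7S)-1-benzoyl-7-[(2E)-4-hydroxy-3-methylbut-2-en-1-yl]-2-methoxy-8,8-dimethyl-3,5-bis(3-methylbut-2-en-1-yl)bicyclo[3.3.1]non-2-ene-4,9-dione
Conditions: NaBH4 (0.5 equiv), MeOH–CH2Cl2, −40 °C
Reagents that add atoms: none
Why: 1,2-Reduction of the enal by NaBH4 at low temperature should be chemoselective over the two ketones flanked by quaternary carbons and the vinylogous ester.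

Step 14
Reactants: 22 (1R,5S,7S)-1-benzoyl-7-[(2E)-4-hydroxy-3-methylbut-2-en-1-yl]-2-methoxy-8,8-dimethyl-3,5-bis(3-methylbut-2-en-1-yl)bicyclo[3.3.1]non-2-ene-4,9-dione
Product: 23 (2E)-4-[(1R,5S,7S)-1-benzoyl-2-methoxy-8,8-dimethyl-3,5-bis(3-methylbut-2-en-1-yl)-4,9-dioxobicyclo[3.3.1]non-2-en-7-yl]-2-methylbut-2-en-1-yl acetate (target)
Conditions: Ac2O, pyridine, DMAP (cat.), CH2Cl2, 0 °C → rt
Reagents that add atoms: acetic anhydride, CC(=O)OC(C)=O
Why: Acetylation of the primary allylic alcohol should complete the target without touching any stereocentre.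

**Compound list**

1 | ethyl benzoylacetate | CCOC(=O)CC(=O)c1ccccc1 | starting material
2 | acetone | CC(C)=O | starting material
3 | ethyl 2-benzoyl-3-methylbut-2-enoate | CCOC(=O)C(C(=O)c1ccccc1)=C(C)C | intermediate
4 | 8-bromo-1,4-dioxaspiro[4.5]decane | BrC1CCC2(CC1)OCCO2 | starting material
5 | (1,4-dioxaspiro[4.5]decan-8-yl)magnesium bromide | Br[Mg]C1CCC2(CC1)OCCO2 | intermediate (not isolated)
6 | ethyl 2-benzoyl-3-(1,4-dioxaspiro[4.5]decan-8-yl)-3-methylbutanoate | CCOC(=O)C(C(=O)c1ccccc1)C(C)(C)C1CCC2(CC1)OCCO2 | intermediate (not isolated)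
7 | ethyl 2-benzoyl-3-methyl-3-(4-oxocyclohexyl)butanoate | CCOC(=O)C(C(=O)c1ccccc1)C(C)(C)C1CCC(=O)CC1 | intermediate
8 | ethyl 2-benzoyl-3-methyl-3-[(4R)-7-oxooxepan-4-yl]butanoate (C2 epimers) | O=C1CC[C@H](CCO1)C(C)(C)C(C(=O)c1ccccc1)C(=O)OCC | intermediate
9 | ethyl 2-benzoyl-3-methyl-3-[(4R)-6-(3-methylbut-2-en-1-yl)-7-oxooxepan-4-yl]butanoate (epimers at C2 and ring C6) | O=C1C(CC=C(C)C)C[C@H](CCO1)C(C)(C)C(C(=O)c1ccccc1)C(=O)OCC | intermediate
10 | ethyl 2-benzoyl-3-[(3R)-1-hydroxy-5-[methoxy(methyl)carbamoyl]-8-methylnon-7-en-3-yl]-3-methylbutanoate | CON(C)C(=O)C(CC=C(C)C)C[C@H](CCO)C(C)(C)C(C(=O)c1ccccc1)C(=O)OCC | intermediate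
11 | 5-bromo-2-methylpent-2-ene | CC(C)=CCCBr | starting material
12 | (4-methylpent-3-en-1-yl)magnesium bromide | CC(C)=CCC[Mg]Br | intermediate (not isolated)
13 | ethyl 2-benzoyl-3-[(3R)-1-hydroxy-10-methyl-5-(3-methylbut-2-en-1-yl)-6-oxoundec-9-en-3-yl]-3-methylbutanoate | CC(C)=CCCC(=O)C(CC=C(C)C)C[C@H](CCO)C(C)(C)C(C(=O)c1ccccc1)C(=O)OCC | intermediate
14 | (5R)-3-benzoyl-4,4-dimethyl-5-[7-methyl-2-(3-methylbut-2-en-1-yl)-3-oxooct-6-en-1-yl]oxepan-2-one (C3 epimers) | O=C1OCC[C@@H](CC(CC=C(C)C)C(=O)CCC=C(C)C)C(C)(C)C1C(=O)c1ccccc1 | intermediate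
15 | methyl (3R,5R)-3-benzoyl-4,4-dimethyl-5-[7-methyl-2-(3-methylbut-2-en-1-yl)-3-oxooct-6-en-1-yl]-2-oxooxepane-3-carbodithioate | CSC(=S)[C@]1(C(=O)c2ccccc2)C(=O)OCC[C@@H](CC(CC=C(C)C)C(=O)CCC=C(C)C)C1(C)C | intermediate
16 | ring B closed: cyclohexanone (C9) bearing at C1 benzoyl and the methyl dithioester, at C5 prenyl and the 5-methylhex-4-enoyl group, at C7 the 2-hydroxyethyl chain, at C8 two methyls; configuration at C1, C5, C7 as in 18 | CSC(=S)[C@]1(C(=O)c2ccccc2)C(=O)[C@](CC=C(C)C)(C(=O)CCC=C(C)C)C[C@H](CCO)C1(C)C | intermediate (not isolated)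
17 | (1R,5S,7R)-1-benzoyl-7-(2-hydroxyethyl)-8,8-dimethyl-3,5-bis(3-methylbut-2-en-1-yl)-2-sulfanylbicyclo[3.3.1]non-2-ene-4,9-dione (enethiol form) | SC1=C(CC=C(C)C)C(=O)[C@]2(CC=C(C)C)C[C@H](CCO)C(C)(C)[C@@]1(C(=O)c1ccccc1)C2=O | intermediate (not isolated)
18 | (1R,5S,7R)-1-benzoyl-7-(2-hydroxyethyl)-8,8-dimethyl-3,5-bis(3-methylbut-2-en-1-yl)-2-(methylsulfanyl)bicyclo[3.3.1]non-2-ene-4,9-dione | CSC1=C(CC=C(C)C)C(=O)[C@]2(CC=C(C)C)C[C@H](CCO)C(C)(C)[C@@]1(C(=O)c1ccccc1)C2=O | intermediate
19 | (1R,5S,7R)-1-benzoyl-7-(2-hydroxyethyl)-2-methoxy-8,8-dimethyl-3,5-bis(3-methylbut-2-en-1-yl)bicyclo[3.3.1]non-2-ene-4,9-dione | COC1=C(CC=C(C)C)C(=O)[C@]2(CC=C(C)C)C[C@H](CCO)C(C)(C)[C@@]1(C(=O)c1ccccc1)C2=O | intermediate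
20 | (1R,5S,7R)-1-benzoyl-2-methoxy-8,8-dimethyl-3,5-bis(3-methylbut-2-en-1-yl)-7-(2-oxoethyl)bicyclo[3.3.1]non-2-ene-4,9-dione | COC1=C(CC=C(C)C)C(=O)[C@]2(CC=C(C)C)C[C@H](CC=O)C(C)(C)[C@@]1(C(=O)c1ccccc1)C2=O | intermediate
21 | (1R,5S,7S)-1-benzoyl-2-methoxy-8,8-dimethyl-7-[(2E)-3-methyl-4-oxobut-2-en-1-yl]-3,5-bis(3-methylbut-2-en-1-yl)bicyclo[3.3.1]non-2-ene-4,9-dione | COC1=C(CC=C(C)C)C(=O)[C@]2(CC=C(C)C)C[C@H](C/C=C(\C)C=O)C(C)(C)[C@@]1(C(=O)c1ccccc1)C2=O | intermediate
22 | (1R,5S,7S)-1-benzoyl-7-[(2E)-4-hydroxy-3-methylbut-2-en-1-yl]-2-methoxy-8,8-dimethyl-3,5-bis(3-methylbut-2-en-1-yl)bicyclo[3.3.1]non-2-ene-4,9-dione | COC1=C(CC=C(C)C)C(=O)[C@]2(CC=C(C)C)C[C@H](C/C=C(\C)CO)C(C)(C)[C@@]1(C(=O)c1ccccc1)C2=O | intermediate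
23 | (2E)-4-[(1R,5S,7S)-1-benzoyl-2-methoxy-8,8-dimethyl-3,5-bis(3-methylbut-2-en-1-yl)-4,9-dioxobicyclo[3.3.1]non-2-en-7-yl]-2-methylbut-2-en-1-yl acetate | COC1=C(CC=C(C)C)C(=O)[C@]2(CC=C(C)C)C[C@H](C/C=C(\C)COC(C)=O)C(C)(C)[C@@]1(C(=O)c1ccccc1)C2=O | target

**Count and risks**

Total steps: 14. Longest linear sequence: 14 (steps 1–14; compound 4 enters at step 2 and compound 11 at step 6).

Steps most likely to fail:

1. Step 9. What may go wrong: acyl transfer away from C1 (benzoyl or the thioacyl group moving to C5 or C3, or retro-Claisen ring opening by alkoxide or thiolate) may outrun the second closure, which must pass through a boat-like ring B. Poor facial selectivity at C5 without recycling of the wrong epimer would have the same effect. Fallback, from 15: run only the first closure (t-BuOK, 1.05 equiv, THF, −78 °C, cold quench) and isolate cyclohexanedione 16. Silylate with TMSOTf/Et3N to give the bis(trimethylsilyl) compound F1, in which C3=C4 is the only possible silyl enol ether and the side-chain alcohol is capped. Then S-methylate the dithioester with MeOTf so that the resulting bis(methylthio)carbenium ion is attacked by the enol silane (Mukaiyama-type closure of ring A); loss of methanethiol and aqueous work-up return the route at 18.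

2. Step 8. What may go wrong: the hindered enolate may not hold CS2 (reversal of the adduct, with direct methylation of the enolate by MeI instead), or the thioacyl group may enter on the wrong face of C1. Fallback, from 14: C-acylate the magnesium chelate (MgCl2, Et3N, methyl chloroformate) to give the methyl ester lactone F2. Run the double Claisen with t-BuOK to give the enol trione F3. O-methylate with TMSCHN2 in MeOH–toluene and separate the C2-methoxy isomer from its C4 regioisomer; the route is rejoined at 19.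

3. Step 2. What may go wrong: the secondary Grignard reagent may reduce or deprotonate the tetrasubstituted acceptor 3 instead of adding to it. Fallback, from Grignard reagent 5: acylate with N-methoxy-N-methylacetamide to give the methyl ketone F4. Condense F4 with 1 (TiCl4, pyridine) to give the alkylidene β-keto ester F5. Form the quaternary carbon by conjugate addition of the small methyl group (Me2CuLi, Et2O, −78 °C); this rejoins the route at 6, which the acidic work-up of step 2 converts into 7.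

**Further compounds**

F1 | step 9 | bis(trimethylsilyl) derivative of 16 (C3=C4 silyl enol ether and side-chain silyl ether) | CSC(=S)[C@]1(C(=O)c2ccccc2)C(=O)[C@](CC=C(C)C)(C(O[Si](C)(C)C)=CCC=C(C)C)C[C@H](CCO[Si](C)(C)C)C1(C)C
F2 | step 8 | methyl (3S,5R)-3-benzoyl-4,4-dimethyl-5-[7-methyl-2-(3-methylbut-2-en-1-yl)-3-oxooct-6-en-1-yl]-2-oxooxepane-3-carboxylate | COC(=O)[C@]1(C(=O)c2ccccc2)C(=O)OCC[C@@H](CC(CC=C(C)C)C(=O)CCC=C(C)C)C1(C)C
F3 | step 8 | (1R,5S,7R)-1-benzoyl-2-hydroxy-7-(2-hydroxyethyl)-8,8-dimethyl-3,5-bis(3-methylbut-2-en-1-yl)bicyclo[3.3.1]non-2-ene-4,9-dione (enol form) | OC1=C(CC=C(C)C)C(=O)[C@]2(CC=C(C)C)C[C@H](CCO)C(C)(C)[C@@]1(C(=O)c1ccccc1)C2=O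
F4 | step 2 | 1-(1,4-dioxaspiro[4.5]decan-8-yl)ethan-1-one | CC(=O)C1CCC2(CC1)OCCO2
F5 | step 2 | ethyl 2-benzoyl-3-(1,4-dioxaspiro[4.5]decan-8-yl)but-2-enoate (E/Z mixture) | CCOC(=O)C(C(=O)c1ccccc1)=C(C)C1CCC2(CC1)OCCO2
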